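**Assumption:** (S)-2-hydroxyhexanoic acid (the hydroxy acid corresponding to L-norleucine) is bought as the single enantiomer. The target is isolated as the free hydroxy acid, which must be kept cold and away from acid because it relactonises.

## Retrosynthetic overview

- Target ⇐ hydroxide opening of the (S)-3-butylphthalide triol ⇐ BBr3 demethylation of its tri-O-methyl ether.
- Diaryl ether C–O bond (key bond) ⇐ visible-light photoredox radical-cation Smiles shift (O-to-O aryl migration) of a depside, a 2,4-dimethoxy-6-pentylphenyl salicylate, to the 2-aryloxybenzoic acid, then lactonisation.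
- Depside ⇐ photochemical acylation: quinoketene from an acetonide-masked resorcylate (benzodioxinone) plus 2,4-dimethoxy-6-pentylphenol (two steps from olivetol dimethyl ether).
- Ring B ⇐ de novo aldol aromatisation of a diketo-dioxinone ⇐ keto-dioxinone dianion plus the (S)-2-silyloxyhexanoyl imidazole from (S)-2-hydroxyhexanoic acid, which supplies the only stereocentre.
- Ring order: ring A is bought intact; ring B (benzene) forms in step 4; the lactone ring forms in step 8 and is opened in step 10.

## Route

**Step 1**
Reactants: 1 (S)-2-hydroxyhexanoic acid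
Product: 3 (S)-2-(tert-butyldimethylsilyloxy)hexanoic acid, via silyl ester 2 (not isolated)
Conditions: t-BuMe2SiCl (2.3 equiv), imidazole, DMF, rt; then K2CO3, MeOH/THF/H2O, rt; aq. KHSO4 to pH 4, 0 °C
Reagents that add atoms: tert-butyldimethylsilyl chloride, CC(C)(C)[Si](C)(C)Cl
Why: Exhaustive silylation followed by selective carbonate cleavage of the labile silyl ester is the standard O-silylation of an α-hydroxy acid, and no bond to the stereocentre is touched, so the bought (S) configuration is carried over unchanged.

**Step 2**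
Reactants: 4 2,2,6-trimethyl-4H-1,3-dioxin-4-one
Product: 5 2,2-dimethyl-6-(2-oxopropyl)-4H-1,3-dioxin-4-one
Conditions: 4 (2 equiv), LiN(SiMe3)2 (2 equiv), THF, −78 °C; AcCl (1 equiv), −78 → −20 °C; 1 M HCl
Reagents that add atoms: acetyl chloride, CC(Cl)=O
Why: The lithium dienolate of the dioxinone is C-acylated at its γ-carbon (vinylogous Claisen condensation), the second equivalent of dienolate absorbing the acidic proton of the keto-dioxinone formed.

**Step 3**
Reactants: 3 (S)-2-(tert-butyldimethylsilyloxy)hexanoic acid; 5 2,2-dimethyl-6-(2-oxopropyl)-4H-1,3-dioxin-4-one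
Product: 7 6-[(S)-5-(tert-butyldimethylsilyloxy)-2,4-dioxononyl]-2,2-dimethyl-4H-1,3-dioxin-4-one, via acyl imidazole 6 (not isolated)
Conditions: 3, 1,1'-carbonyldiimidazole (1.1 equiv), THF, rt; added to 5 (3 equiv)/LiN(i-Pr)2 (6 equiv), THF, −78 → −40 °C; 1 M HCl, 0 °C
Reagents that add atoms: none
Why: Crossed Claisen condensation of the 1,3-dianion of 5 at its terminal carbon with the N-acylimidazole gives the triketide, which is at once stored as a delocalised enolate pointing away from the α-silyloxy carbon, so the (S) centre is retained as with protected α-amino acyl donors in the same chemistry.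

**Step 4**
Reactants: 7 6-[(S)-5-(tert-butyldimethylsilyloxy)-2,4-dioxononyl]-2,2-dimethyl-4H-1,3-dioxin-4-one
Product: 9 (S)-5-[1-(tert-butyldimethylsilyloxy)pentyl]-7-methoxy-2,2-dimethyl-4H-benzo[d][1,3]dioxin-4-one, via phenol 8 (not isolated)
Conditions: Et3N, CH2Cl2, rt, 16 h; evaporate; then MeI, K2CO3, acetone, rt
Reagents that add atoms: iodomethane, CI
Why: Base-mediated intramolecular aldol condensation–dehydration (biomimetic polyketide aromatisation) builds ring B as a resorcylate whose ortho-hydroxy acid stays masked as the acetonide, so only the para hydroxyl is free for Williamson methylation, and the stereocentre is not involved.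

**Step 5**
Reactants: 10 1,3-dimethoxy-5-pentylbenzene (olivetol dimethyl ether)
Product: 11 2-bromo-1,5-dimethoxy-3-pentylbenzene
Conditions: N-bromosuccinimide (1.0 equiv), MeCN, 0 °C → rt
Reagents that add atoms: N-bromosuccinimide, O=C1CCC(=O)N1Br
Why: Electrophilic aromatic bromination goes para to one methoxy group and ortho to the other, at the carbon next to the pentyl chain, as it does with 3,5-dimethoxytoluene.

**Step 6**
Reactants: 11 2-bromo-1,5-dimethoxy-3-pentylbenzene
Product: 14 2,4-dimethoxy-6-pentylphenol, via aryllithium 12 (not isolated), via boronate 13 (not isolated)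
Conditions: n-BuLi, THF, −78 °C; B(OMe)3, −78 °C → rt; then 30% H2O2, AcOH, 0 °C → rt
Reagents that add atoms: hydrogen peroxide, OO
Why: Lithium–bromine exchange, borylation and oxidative carbon-to-oxygen migration of the arylboronate replace bromine by hydroxyl at the same carbon.

**Step 7**
Reactants: 9 (S)-5-[1-(tert-butyldimethylsilyloxy)pentyl]-7-methoxy-2,2-dimethyl-4H-benzo[d][1,3]dioxin-4-one; 14 2,4-dimethoxy-6-pentylphenol
Product: 16 2,4-dimethoxy-6-pentylphenyl (S)-2-[1-(tert-butyldimethylsilyloxy)pentyl]-6-hydroxy-4-methoxybenzoate, via quinoketene 15 (not isolated)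
Conditions: 14 (2.5 equiv), hν (300 nm), CH2Cl2 (0.02 M), N2, rt
Reagents that add atoms: none
Why: Photolysis of the benzodioxinone extrudes acetone to give an ortho-quinoketene whose unhindered ketene carbon is captured by the hindered phenol (photochemical acylation via a quinoketene), which delivers the depside with the salicylate hydroxyl set free.

**Step 8**
Reactants: 16 2,4-dimethoxy-6-pentylphenyl (S)-2-[1-(tert-butyldimethylsilyloxy)pentyl]-6-hydroxy-4-methoxybenzoate
Product: 18 (S)-3-butyl-7-(2,4-dimethoxy-6-pentylphenoxy)-5-methoxyisobenzofuran-1(3H)-one, via acid 17 (not isolated)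
Conditions: 3,6-di-tert-butyl-9-mesityl-10-phenylacridinium tetrafluoroborate (5 mol%), ClCH2CH2Cl/(CF3)2CHOH 4:1 (0.02 M), 456 nm LEDs, N2, rt, 24 h; evaporate; then HCl (1.25 M in MeOH), 40 °C
Reagents that add atoms: none
Why: Proposed new method: a photoredox cation-radical Smiles rearrangement (O-to-O aryl shift of a depside), in which the excited acridinium (about +2.0 V vs SCE) oxidises the 2,4-dimethoxy-6-pentylphenyl ester ring (about +1.5 V) in preference to the salicylate ring (about +1.8 V), the hole is largest at the ester-bearing ipso carbon (para to one methoxy group and ortho to the other), the salicylate OH adds there through a six-membered spiro 1,3-benzodioxin-4-one radical cation, loss of the proton and heterolysis of the better leaving carboxylate give the radical cation of the diaryl ether, and this takes the electron back from the acridine radical (redox neutral and downhill because the aryloxy arene is easier to oxidise than the acyloxy arene); acid methanolysis then removes the silyl group and the hydroxy acid lactonises by acyl substitution with retention at the (S) centre; the closest known reaction types are the acridinium-photocatalysed cation-radical-accelerated nucleophilic aromatic substitution of alkoxyarenes and the base-mediated Smiles rearrangement of depsides that carry electron-poor O-aryl rings.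

**Step 9**
Reactants: 18 (S)-3-butyl-7-(2,4-dimethoxy-6-pentylphenoxy)-5-methoxyisobenzofuran-1(3H)-one
Product: 19 (S)-3-butyl-7-(2,4-dihydroxy-6-pentylphenoxy)-5-hydroxyisobenzofuran-1(3H)-one
Conditions: BBr3 (8 equiv), CH2Cl2, −78 → 0 °C; H2O, 0 °C
Reagents that add atoms: none
Why: Lewis-acid demethylation of the three aryl methyl ethers leaves the diaryl ether untouched, and the lactone carbon, meta to both ring oxygens and ortho to the carbonyl, cannot ionise, so the (S) centre survives as in BBr3 demethylations of methoxyphthalides.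

**Step 10**
Reactants: 19 (S)-3-butyl-7-(2,4-dihydroxy-6-pentylphenoxy)-5-hydroxyisobenzofuran-1(3H)-one
Product: 20 (S)-2-(2,4-dihydroxy-6-pentylphenoxy)-4-hydroxy-6-(1-hydroxypentyl)benzoic acid (CNP0272660.1)
Conditions: LiOH (6 equiv), degassed THF/H2O, Ar, 0 °C → rt; then 0 °C, 0.5 M HCl to pH 3–4, immediate EtOAc extraction, evaporation below 20 °C
Reagents that add atoms: lithium hydroxide, [Li+].[OH-]
Why: Saponification by acyl–oxygen cleavage leaves the bond between oxygen and the stereocentre intact (configuration retained), and cold, brief acidification with immediate extraction gives the free hydroxy acid before it can relactonise.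

## Compound list

1 | (S)-2-hydroxyhexanoic acid | CCCC[C@H](O)C(=O)O | starting material
2 | tert-butyldimethylsilyl (S)-2-(tert-butyldimethylsilyloxy)hexanoate | CCCC[C@H](O[Si](C)(C)C(C)(C)C)C(=O)O[Si](C)(C)C(C)(C)C | intermediate
3 | (S)-2-(tert-butyldimethylsilyloxy)hexanoic acid | CCCC[C@H](O[Si](C)(C)C(C)(C)C)C(=O)O | intermediate
4 | 2,2,6-trimethyl-4H-1,3-dioxin-4-one | CC1=CC(=O)OC(C)(C)O1 | starting material
5 | 2,2-dimethyl-6-(2-oxopropyl)-4H-1,3-dioxin-4-one | CC(=O)CC1=CC(=O)OC(C)(C)O1 | intermediate
6 | (S)-2-(tert-butyldimethylsilyloxy)-1-(1H-imidazol-1-yl)hexan-1-one | CCCC[C@H](O[Si](C)(C)C(C)(C)C)C(=O)n1ccnc1 | intermediate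
7 | 6-[(S)-5-(tert-butyldimethylsilyloxy)-2,4-dioxononyl]-2,2-dimethyl-4H-1,3-dioxin-4-one | CCCC[C@H](O[Si](C)(C)C(C)(C)C)C(=O)CC(=O)CC1=CC(=O)OC(C)(C)O1 | intermediate
8 | (S)-5-[1-(tert-butyldimethylsilyloxy)pentyl]-7-hydroxy-2,2-dimethyl-4H-benzo[d][1,3]dioxin-4-one | CCCC[C@H](O[Si](C)(C)C(C)(C)C)c1cc(O)cc2OC(C)(C)OC(=O)c12 | intermediate
9 | (S)-5-[1-(tert-butyldimethylsilyloxy)pentyl]-7-methoxy-2,2-dimethyl-4H-benzo[d][1,3]dioxin-4-one | CCCC[C@H](O[Si](C)(C)C(C)(C)C)c1cc(OC)cc2OC(C)(C)OC(=O)c12 | intermediate
10 | 1,3-dimethoxy-5-pentylbenzene | CCCCCc1cc(OC)cc(OC)c1 | starting material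
11 | 2-bromo-1,5-dimethoxy-3-pentylbenzene | CCCCCc1cc(OC)cc(OC)c1Br | intermediate
12 | (2,4-dimethoxy-6-pentylphenyl)lithium | CCCCCc1cc(OC)cc(OC)c1[Li] | intermediate
13 | dimethyl (2,4-dimethoxy-6-pentylphenyl)boronate | CCCCCc1cc(OC)cc(OC)c1B(OC)OC | intermediate
14 | 2,4-dimethoxy-6-pentylphenol | CCCCCc1cc(OC)cc(OC)c1O | intermediate
15 | (S)-5-[1-(tert-butyldimethylsilyloxy)pentyl]-3-methoxy-6-(oxomethylidene)cyclohexa-2,4-dien-1-one | CCCC[C@H](O[Si](C)(C)C(C)(C)C)C1=CC(OC)=CC(=O)C1=C=O | intermediate
16 | 2,4-dimethoxy-6-pentylphenyl (S)-2-[1-(tert-butyldimethylsilyloxy)pentyl]-6-hydroxy-4-methoxybenzoate | CCCC[C@H](O[Si](C)(C)C(C)(C)C)c1cc(OC)cc(O)c1C(=O)Oc1c(OC)cc(OC)cc1CCCCC | intermediate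
17 | (S)-2-[1-(tert-butyldimethylsilyloxy)pentyl]-6-(2,4-dimethoxy-6-pentylphenoxy)-4-methoxybenzoic acid | CCCC[C@H](O[Si](C)(C)C(C)(C)C)c1cc(OC)cc(Oc2c(OC)cc(OC)cc2CCCCC)c1C(=O)O | intermediate
18 | (S)-3-butyl-7-(2,4-dimethoxy-6-pentylphenoxy)-5-methoxyisobenzofuran-1(3H)-one | CCCC[C@@H]1OC(=O)c2c(Oc3c(OC)cc(OC)cc3CCCCC)cc(OC)cc21 | intermediate
19 | (S)-3-butyl-7-(2,4-dihydroxy-6-pentylphenoxy)-5-hydroxyisobenzofuran-1(3H)-one | CCCC[C@@H]1OC(=O)c2c(Oc3c(O)cc(O)cc3CCCCC)cc(O)cc21 | intermediate
20 | (S)-2-(2,4-dihydroxy-6-pentylphenoxy)-4-hydroxy-6-(1-hydroxypentyl)benzoic acid | CCCC[C@H](O)c1cc(O)cc(Oc2c(O)cc(O)cc2CCCCC)c1C(=O)O | target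

## Step count and risks

Total steps: 10. Longest linear sequence: 7 steps (1 → 3 → 7 → 9 → 16 → 18 → 19 → 20; steps 1, 3, 4, 7, 8, 9, 10).

**Step 8 (new photoredox Smiles shift) is the most uncertain.** The ring-closing attack needs the minor s-cis ester rotamer, the hydrogen-bonded salicylate OH is a weak nucleophile, and the product is easier to oxidise than 16. A seven-membered attack at the neighbouring methoxy-bearing carbon could give a depsidone by-product. The fallback uses known chemistry and sets out from 9. Bu4NF in THF removes the silyl group, and the alkoxide opens the dioxinone with loss of acetone to give (S)-3-butyl-7-hydroxy-5-methoxyisobenzofuran-1(3H)-one F1. Tf2O and pyridine in CH2Cl2 convert it into (S)-1-butyl-6-methoxy-3-oxo-1,3-dihydroisobenzofuran-4-yl trifluoromethanesulfonate F2. A palladium-catalysed diaryl ether coupling of F2 with phenol 14 (Pd(OAc)2, di-tert-butyl(2',4',6'-triisopropylbiphenyl-2-yl)phosphine, K3PO4, toluene, 100 °C) then forms the C–O bond and comes back to the route at 18. This pairing, an electron-poor aryl electrophile with an electron-rich phenol, is the favourable one for that coupling.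

**Step 7 (photochemical acylation).** The doubly ortho-substituted phenol 14 may trap the quinoketene slowly, and over-irradiation can erode the aryl salicylate by photo-Fries chemistry. The fallback sets out from 9. KOH in aqueous DMSO at 60 °C opens the acetonide to (S)-2-[1-(tert-butyldimethylsilyloxy)pentyl]-6-hydroxy-4-methoxybenzoic acid F3. This is esterified with 14 by the classical carbodiimide depside synthesis (N,N'-dicyclohexylcarbodiimide, catalytic 4-(dimethylamino)pyridine, CH2Cl2, rt), which comes back to the route at 16.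

**Step 3 (Claisen condensation).** The dianion has to tolerate the imidazole N–H released on activation (hence three equivalents of dianion) and an α-oxygenated acyl donor. The fallback sets out from 3. Amide coupling with N,O-dimethylhydroxylamine hydrochloride (EDC·HCl, HOBt, i-Pr2NEt, CH2Cl2) gives the isolated Weinreb amide (S)-2-(tert-butyldimethylsilyloxy)-N-methoxy-N-methylhexanamide F4. Its addition to the dianion of 5 (2.2 equiv, LiN(i-Pr)2, THF, −78 → 0 °C) passes through a stable chelated tetrahedral intermediate with no proton source present and comes back to the route at 7.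

## Further compounds

F1 | step 8 | (S)-3-butyl-7-hydroxy-5-methoxyisobenzofuran-1(3H)-one | CCCC[C@@H]1OC(=O)c2c(O)cc(OC)cc21
F2 | step 8 | (S)-1-butyl-6-methoxy-3-oxo-1,3-dihydroisobenzofuran-4-yl trifluoromethanesulfonate | CCCC[C@@H]1OC(=O)c2c(OS(=O)(=O)C(F)(F)F)cc(OC)cc21
F3 | step 7 | (S)-2-[1-(tert-butyldimethylsilyloxy)pentyl]-6-hydroxy-4-methoxybenzoic acid | CCCC[C@H](O[Si](C)(C)C(C)(C)C)c1cc(OC)cc(O)c1C(=O)O
F4 | step 3 | (S)-2-(tert-butyldimethylsilyloxy)-N-methoxy-N-methylhexanamide | CCCC[C@H](O[Si](C)(C)C(C)(C)C)C(=O)N(C)OC
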